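**Plan**
- **Cuts.** Ring C is opened at C4–C4a (the aryl ketone bond). Next the benzylic ether C2–O1 is cut, and last the C8–C1'' bond to the side chain (C1'' sits on C8, C4'' is the CH2OH carbon). This leaves an iodinated phloroglucinol bis-MOM ether, a 1-aryl-1,3-propanediol and a C10 alkyl iodide.
- **Enabling feature.** In ring A, C4a lies ortho to O1, ortho to the 5-oxygen and para to the 7-oxygen. With C8 substituted it is the only carbon ortho to O1 that still bears hydrogen, so an acyl group tethered through O1–C2–C3 can close ring C only there.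
- **Forward order.** Rings A and B come from phloroglucinol and 4-hydroxy-2-methoxybenzaldehyde. They are joined at O1–C2 (Mitsunobu), the chain is attached at C8 (Negishi), C4 is oxidised to the acid, ring C is closed last, and one acidic methanolysis unmasks the target.
- **Stereochemistry.** C3'' is bought with (S)-3-bromo-2-methylpropan-1-ol. C2'' is set by an Evans alkylation. C2 comes from a catalytic asymmetric allylboration that gives the (R)-carbinol, which is inverted in the Mitsunobu step.

Key step: step 17

Assumption: the (R)-configured binaphthyl phosphoric acid of step 10 is taken to direct the allyl group to the Re face of the 2-methoxy-substituted aryl aldehyde, as it does with other benzaldehydes.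

Step 1
Reactants: 1 (S)-3-bromo-2-methylpropan-1-ol
Product: 2 (S)-(3-bromo-2-methylpropoxy)(tert-butyl)dimethylsilane
Conditions: TBSCl, imidazole, CH2Cl2, 0 °C to rt
Reagents that add atoms: tert-butyldimethylsilyl chloride, CC(C)(C)[Si](C)(C)Cl
Why: Routine imidazole-assisted O-silylation of a primary alcohol, which leaves the purchased stereocentre (future C3'') untouched and masks the future C4'' hydroxyl with a group that falls in the final acid step.

Step 2
Reactants: 2 (S)-(3-bromo-2-methylpropoxy)(tert-butyl)dimethylsilane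
Product: 4 (R)-4-(tert-butyldimethylsilyloxy)-3-methylbutanoic acid, via Grignard reagent 3 (not isolated)
Conditions: Mg, THF, 40 °C; CO2, −40 to 0 °C; cold 0.5 M HCl
Reagents that add atoms: carbon dioxide, O=C=O; magnesium, [Mg] (held only by 3)
Why: Grignard formation and carboxylation add the one carbon that becomes C1'', the stereocentre being β to magnesium and therefore unable to epimerise, while a γ-silyloxy group is too poor a leaving group to be expelled.

Step 3
Reactants: 4 (R)-4-(tert-butyldimethylsilyloxy)-3-methylbutanoic acid; 5 (S)-4-benzyloxazolidin-2-one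
Product: 7 (S)-4-benzyl-3-[(R)-4-(tert-butyldimethylsilyloxy)-3-methylbutanoyl]oxazolidin-2-one, via mixed pivalic anhydride 6 (not isolated)
Conditions: t-BuCOCl, Et3N, THF, −20 °C; then LiCl, 5, −20 °C to rt
Reagents that add atoms: pivaloyl chloride, CC(C)(C)C(=O)Cl (held only by 6)
Why: N-acylation of the oxazolidinone through a mixed pivalic anhydride with LiCl and Et3N is the standard mild entry to Evans imides and needs no strong base next to the silyl ether.

Step 4
Reactants: 7 (S)-4-benzyl-3-[(R)-4-(tert-butyldimethylsilyloxy)-3-methylbutanoyl]oxazolidin-2-one; 8 1-bromo-3-methylbut-2-ene (prenyl bromide)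
Product: 10 (S)-4-benzyl-3-{(S)-2-[(R)-1-(tert-butyldimethylsilyloxy)propan-2-yl]-5-methylhex-4-enoyl}oxazolidin-2-one, via sodium enolate 9 (not isolated)
Conditions: NaN(SiMe3)2, THF, −78 °C; 8, −78 to −40 °C
Reagents that add atoms: sodium bis(trimethylsilyl)amide, [Na+].C[Si](C)(C)[N-][Si](C)(C)C (its sodium is held only by 9)
Why: Evans asymmetric alkylation, in which the chelated (Z)-enolate 9 is attacked by the reactive allylic bromide on the face away from the benzyl group, so that the auxiliary sets C2'' (S in 10, R in the target after the change of priorities) and overrides the small bias of the neighbouring methyl-bearing centre.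

Step 5
Reactants: 10 (S)-4-benzyl-3-{(S)-2-[(R)-1-(tert-butyldimethylsilyloxy)propan-2-yl]-5-methylhex-4-enoyl}oxazolidin-2-one
Product: 11 (S)-2-[(R)-1-(tert-butyldimethylsilyloxy)propan-2-yl]-5-methylhex-4-en-1-ol
Conditions: LiBH4, THF–Et2O, 0 °C to rt
Reagents that add atoms: none
Why: Reductive cleavage of the imide with LiBH4 should give the primary alcohol without enolisation at C2'' and without touching the alkene or the silyl ether, and it returns the auxiliary.

Step 6
Reactants: 11 (S)-2-[(R)-1-(tert-butyldimethylsilyloxy)propan-2-yl]-5-methylhex-4-en-1-ol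
Product: 12 tert-butyl{[(2R,3S)-3-(iodomethyl)-2,6-dimethylhept-5-en-1-yl]oxy}dimethylsilane
Conditions: I2, PPh3, imidazole, CH2Cl2, 0 °C to rt, dark
Reagents that add atoms: iodine, II
Why: Appel-type iodination replaces the primary hydroxyl by SN2 at a CH2 group, so neither stereocentre takes part and the buffered medium spares the alkene and the silyl ether.

Step 7
Reactants: 13 phloroglucinol (benzene-1,3,5-triol)
Product: 14 3,5-bis(methoxymethoxy)phenol
Conditions: MOMCl (2.0 equiv), i-Pr2NEt, DMF, 0 °C to rt
Reagents that add atoms: chloromethyl methyl ether, COCCl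
Why: Williamson-type O-alkylation of two of three equivalent phenols, where only the degree and not the site of alkylation has to be controlled, so that stoichiometry and chromatographic removal and recycling of the mono- and tris-ethers suffice at this cheap first step.

Step 8
Reactants: 14 3,5-bis(methoxymethoxy)phenol
Product: 15 2-iodo-3,5-bis(methoxymethoxy)phenol
Conditions: N-iodosuccinimide (1.0 equiv), CH2Cl2, −40 to 0 °C, dark
Reagents that add atoms: N-iodosuccinimide, O=C1CCC(=O)N1I
Why: Electrophilic aromatic iodination of a highly activated phenol, in which the two equivalent carbons between OH and OMOM are less crowded than the carbon between the two OMOM groups and lie ortho to the strongest donor, so that iodine should enter there and mark the future C8 next to the one free oxygen (future O1).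

Step 9
Reactants: 16 4-hydroxy-2-methoxybenzaldehyde
Product: 17 4-formyl-3-methoxyphenyl acetate
Conditions: Ac2O, pyridine, CH2Cl2, 0 °C to rt
Reagents that add atoms: acetic anhydride, CC(=O)OC(C)=O
Why: Simple phenol acetylation, which turns the para oxygen from a strong into a weak donor and so later keeps the benzylic C–O bonds at the future C2 from ionising.

Step 10
Reactants: 17 4-formyl-3-methoxyphenyl acetate; 18 allylboronic acid pinacol ester
Product: 19 4-[(R)-1-hydroxybut-3-en-1-yl]-3-methoxyphenyl acetate
Conditions: 18 (1.2 equiv), (R)-3,3'-bis(2,4,6-triisopropylphenyl)-1,1'-binaphthyl-2,2'-diyl hydrogen phosphate (5 mol %), toluene, −30 °C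
Reagents that add atoms: none
Why: Chiral phosphoric acid-catalysed allylboration through a closed chair transition state, in which the acid binds a boronate oxygen and the formyl hydrogen and exposes the Re face of the aldehyde, so that the catalyst sets the carbinol centre as R under neutral conditions that the aryl acetate tolerates.

Step 11
Reactants: 19 4-[(R)-1-hydroxybut-3-en-1-yl]-3-methoxyphenyl acetate
Product: 21 4-[(R)-1,3-dihydroxypropyl]-3-methoxyphenyl acetate, via secondary ozonide 20 (not isolated)
Conditions: O3, CH2Cl2, −78 °C; BH3·SMe2, −78 °C to rt; MeOH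
Reagents that add atoms: ozone, [O-][O+]=O
Why: Ozonolysis of the only alkene with reductive work-up of the ozonide by borane removes the terminal carbon and gives the 1,3-diol, the electrophilic hydride source being chosen because it spares the aryl acetate that a basic borohydride work-up in methanol would cleave.

Step 12
Reactants: 21 4-[(R)-1,3-dihydroxypropyl]-3-methoxyphenyl acetate
Product: 22 4-[(R)-1-hydroxy-3-(triethylsilyloxy)propyl]-3-methoxyphenyl acetate
Conditions: TESCl (1.05 equiv), imidazole, CH2Cl2, −40 to −20 °C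
Reagents that add atoms: chlorotriethylsilane, CC[Si](Cl)(CC)CC
Why: Sterically controlled monosilylation of the primary over the ortho-flanked secondary benzylic hydroxyl, with triethylsilyl chosen because it can later be removed beside the primary TBS ether.

Step 13
Reactants: 15 2-iodo-3,5-bis(methoxymethoxy)phenol; 22 4-[(R)-1-hydroxy-3-(triethylsilyloxy)propyl]-3-methoxyphenyl acetate
Product: 23 4-{(S)-1-[2-iodo-3,5-bis(methoxymethoxy)phenoxy]-3-(triethylsilyloxy)propyl}-3-methoxyphenyl acetate
Conditions: PPh3, DIAD, toluene, −10 °C to rt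
Reagents that add atoms: none
Why: Mitsunobu etherification, in which the fairly acidic ortho-iodophenol displaces the oxyphosphonium group by SN2 with inversion and turns the (R)-carbinol into the (S)-ether (future C2), the non-polar solvent, the low temperature and the 4-acetate all working against an ionised pathway.

Step 14
Reactants: 12 tert-butyl{[(2R,3S)-3-(iodomethyl)-2,6-dimethylhept-5-en-1-yl]oxy}dimethylsilane; 23 4-{(S)-1-[2-iodo-3,5-bis(methoxymethoxy)phenoxy]-3-(triethylsilyloxy)propyl}-3-methoxyphenyl acetate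
Product: 25 4-[(S)-1-{2-[(2R,3R)-4-(tert-butyldimethylsilyloxy)-3-methyl-2-(3-methylbut-2-en-1-yl)butyl]-3,5-bis(methoxymethoxy)phenoxy}-3-(triethylsilyloxy)propyl]-3-methoxyphenyl acetate, via alkylzinc iodide 24 (not isolated)
Conditions: 12, Zn dust (activated with BrCH2CH2Br and Me3SiCl), LiCl, THF, 40 °C; then 23, Pd(OAc)2 (5 mol %), 2-dicyclohexylphosphino-2',6'-dimethoxybiphenyl (10 mol %), THF, rt to 45 °C
Reagents that add atoms: zinc, [Zn] (held only by 24)
Why: Negishi sp3–sp2 cross-coupling, in which zinc inserts into the primary C–I bond without touching the stereocentres and a bulky electron-rich biarylphosphine on zerovalent palladium promotes oxidative addition to the electron-rich doubly ortho-substituted aryl iodide and reductive elimination ahead of β-hydride loss, while the organozinc halide tolerates acetate, silyl ethers and acetals.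

Step 15
Reactants: 25 4-[(S)-1-{2-[(2R,3R)-4-(tert-butyldimethylsilyloxy)-3-methyl-2-(3-methylbut-2-en-1-yl)butyl]-3,5-bis(methoxymethoxy)phenoxy}-3-(triethylsilyloxy)propyl]-3-methoxyphenyl acetate
Product: 26 4-[(S)-1-{2-[(2R,3R)-4-(tert-butyldimethylsilyloxy)-3-methyl-2-(3-methylbut-2-en-1-yl)butyl]-3,5-bis(methoxymethoxy)phenoxy}-3-hydroxypropyl]-3-methoxyphenyl acetate
Conditions: pyridinium p-toluenesulfonate (0.2 equiv), MeOH–CH2Cl2, 0 °C
Reagents that add atoms: none
Why: Mildly acid-catalysed methanolysis distinguishes the triethylsilyl from the tert-butyldimethylsilyl ether by rate and is too weak to attack the aryl MOM acetals, the aryl acetate or the benzylic ether.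

Step 16
Reactants: 26 4-[(S)-1-{2-[(2R,3R)-4-(tert-butyldimethylsilyloxy)-3-methyl-2-(3-methylbut-2-en-1-yl)butyl]-3,5-bis(methoxymethoxy)phenoxy}-3-hydroxypropyl]-3-methoxyphenyl acetate
Product: 28 (S)-3-(4-acetoxy-2-methoxyphenyl)-3-{2-[(2R,3R)-4-(tert-butyldimethylsilyloxy)-3-methyl-2-(3-methylbut-2-en-1-yl)butyl]-3,5-bis(methoxymethoxy)phenoxy}propanoic acid, via aldehyde 27 (not isolated)
Conditions: 2,2,6,6-tetramethylpiperidin-1-oxyl (0.2 equiv), PhI(OAc)2 (2.5 equiv), MeCN–H2O, 0 °C to rt
Reagents that add atoms: water, O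
Why: Oxoammonium-mediated oxidation in aqueous acetonitrile carries the primary alcohol through the aldehyde hydrate to the acid in one flask under weakly acidic, chlorine-free conditions, which avoids β-elimination of the aryloxide from 27, halogenation of ring A and attack on the alkene.

Step 17
Reactants: 28 (S)-3-(4-acetoxy-2-methoxyphenyl)-3-{2-[(2R,3R)-4-(tert-butyldimethylsilyloxy)-3-methyl-2-(3-methylbut-2-en-1-yl)butyl]-3,5-bis(methoxymethoxy)phenoxy}propanoic acid
Product: 30 (2S)-2-(4-acetoxy-2-methoxyphenyl)-8-[(2R,3R)-4-(tert-butyldimethylsilyloxy)-3-methyl-2-(3-methylbut-2-en-1-yl)butyl]-5,7-bis(methoxymethoxy)chroman-4-one, via acyl trifluoroacetate 29 (not isolated)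
Conditions: (CF3CO)2O (1.5 equiv), CH2Cl2 (0.02 M), −20 to 0 °C, no Lewis acid; cold aq NaHCO3
Reagents that add atoms: trifluoroacetic anhydride, O=C(OC(=O)C(F)(F)F)C(F)(F)F (its acyl group is held only by 29)
Why: The acid is converted by (CF3CO)2O into the acyl trifluoroacetate 29, C4a of ring A attacks its polarised acyl carbon, and loss of trifluoroacetate and of the C4a proton from the arenium ion gives the aryl ketone; this is an intramolecular Friedel–Crafts acylation through a mixed anhydride, the reaction type long used to turn 3-aryloxypropanoic acids into chroman-4-ones. Ring C closes as a six-membered ring in the 6-exo-trig mode at the acyl carbon, with the attacking C4a=C8a bond lying inside the new ring. No stereocentre is formed, and C2, C2'' and C3'' are only carried through. Regioselectivity is fixed by the substrate, because the tether from O1 reaches only the two ortho carbons and C8 is alkylated, whereas C6, though activated, would demand a bridged closure. The combined push of O1 and 5-OMOM (both ortho) and 7-OMOM (para) makes C4a nucleophilic enough that no Lewis acid is needed, so the MOM acetals, the silyl ether and the trisubstituted alkene see only dilute CF3CO2H at or below 0 °C, and the small excess of anhydride keeps intermolecular trifluoroacetylation at C6 from competing. Retention at C2 requires that the C2–O1 bond does not ionise, which the 4'-acetate secures by withholding the para oxygen lone pair from the benzylic position.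

Step 18
Reactants: 30 (2S)-2-(4-acetoxy-2-methoxyphenyl)-8-[(2R,3R)-4-(tert-butyldimethylsilyloxy)-3-methyl-2-(3-methylbut-2-en-1-yl)butyl]-5,7-bis(methoxymethoxy)chroman-4-one
Product: 31 (2S)-5,7-dihydroxy-2-(4-hydroxy-2-methoxyphenyl)-8-[(2R,3R)-4-hydroxy-3-methyl-2-(3-methylbut-2-en-1-yl)butyl]chroman-4-one
Conditions: HCl (1.25 M in MeOH), 40 °C
Reagents that add atoms: none
Why: Acid-catalysed transacetalisation, transesterification and desilylation in methanol should remove both MOM groups, the acetate and the TBS group in one operation, acid rather than base being used because it does not open the flavanone to the chalcone (which would scramble C2), and none of the freed hydroxyls can trap the alkene in a five- or six-membered ring.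

**Compound list**
1 | (S)-3-bromo-2-methylpropan-1-ol | BrC[C@@H](C)CO | starting material
2 | (S)-(3-bromo-2-methylpropoxy)(tert-butyl)dimethylsilane | BrC[C@@H](C)CO[Si](C)(C)C(C)(C)C | intermediate
3 | (S)-[3-(tert-butyldimethylsilyloxy)-2-methylpropyl]magnesium bromide, formed in situ | Br[Mg]C[C@@H](C)CO[Si](C)(C)C(C)(C)C | intermediate
4 | (R)-4-(tert-butyldimethylsilyloxy)-3-methylbutanoic acid | OC(=O)C[C@@H](C)CO[Si](C)(C)C(C)(C)C | intermediate
5 | (S)-4-benzyloxazolidin-2-one | O=C1N[C@@H](Cc2ccccc2)CO1 | starting material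
6 | (R)-4-(tert-butyldimethylsilyloxy)-3-methylbutanoic pivalic anhydride, formed in situ | CC(C)(C)C(=O)OC(=O)C[C@@H](C)CO[Si](C)(C)C(C)(C)C | intermediate
7 | (S)-4-benzyl-3-[(R)-4-(tert-butyldimethylsilyloxy)-3-methylbutanoyl]oxazolidin-2-one | O=C(C[C@@H](C)CO[Si](C)(C)C(C)(C)C)N1[C@@H](Cc2ccccc2)COC1=O | intermediate
8 | 1-bromo-3-methylbut-2-ene (prenyl bromide) | CC(C)=CCBr | starting material
9 | sodium (Z)-enolate of imide 7, formed in situ | [Na+].[O-]/C(=C\[C@@H](C)CO[Si](C)(C)C(C)(C)C)N1[C@@H](Cc2ccccc2)COC1=O | intermediate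
10 | (S)-4-benzyl-3-{(S)-2-[(R)-1-(tert-butyldimethylsilyloxy)propan-2-yl]-5-methylhex-4-enoyl}oxazolidin-2-one | O=C([C@@H](CC=C(C)C)[C@@H](C)CO[Si](C)(C)C(C)(C)C)N1[C@@H](Cc2ccccc2)COC1=O | intermediate
11 | (S)-2-[(R)-1-(tert-butyldimethylsilyloxy)propan-2-yl]-5-methylhex-4-en-1-ol | OC[C@@H](CC=C(C)C)[C@@H](C)CO[Si](C)(C)C(C)(C)C | intermediate
12 | tert-butyl{[(2R,3S)-3-(iodomethyl)-2,6-dimethylhept-5-en-1-yl]oxy}dimethylsilane | IC[C@@H](CC=C(C)C)[C@@H](C)CO[Si](C)(C)C(C)(C)C | intermediate
13 | phloroglucinol (benzene-1,3,5-triol) | Oc1cc(O)cc(O)c1 | starting material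
14 | 3,5-bis(methoxymethoxy)phenol | Oc1cc(OCOC)cc(OCOC)c1 | intermediate
15 | 2-iodo-3,5-bis(methoxymethoxy)phenol | Oc1cc(OCOC)cc(OCOC)c1I | intermediate
16 | 4-hydroxy-2-methoxybenzaldehyde | COc1cc(O)ccc1C=O | starting material
17 | 4-formyl-3-methoxyphenyl acetate | COc1cc(OC(C)=O)ccc1C=O | intermediate
18 | allylboronic acid pinacol ester (2-allyl-4,4,5,5-tetramethyl-1,3,2-dioxaborolane) | C=CCB1OC(C)(C)C(C)(C)O1 | starting material
19 | 4-[(R)-1-hydroxybut-3-en-1-yl]-3-methoxyphenyl acetate | COc1cc(OC(C)=O)ccc1[C@H](O)CC=C | intermediate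
20 | 4-[(R)-1-hydroxy-2-(1,2,4-trioxolan-3-yl)ethyl]-3-methoxyphenyl acetate (both epimers at the trioxolane carbon), formed in situ | COc1cc(OC(C)=O)ccc1[C@H](O)CC1OCOO1 | intermediate
21 | 4-[(R)-1,3-dihydroxypropyl]-3-methoxyphenyl acetate | COc1cc(OC(C)=O)ccc1[C@H](O)CCO | intermediate
22 | 4-[(R)-1-hydroxy-3-(triethylsilyloxy)propyl]-3-methoxyphenyl acetate | COc1cc(OC(C)=O)ccc1[C@H](O)CCO[Si](CC)(CC)CC | intermediate
23 | 4-{(S)-1-[2-iodo-3,5-bis(methoxymethoxy)phenoxy]-3-(triethylsilyloxy)propyl}-3-methoxyphenyl acetate | COc1cc(OC(C)=O)ccc1[C@@H](Oc1cc(OCOC)cc(OCOC)c1I)CCO[Si](CC)(CC)CC | intermediate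
24 | [(2S,3R)-4-(tert-butyldimethylsilyloxy)-3-methyl-2-(3-methylbut-2-en-1-yl)butyl]zinc iodide, formed in situ | I[Zn]C[C@@H](CC=C(C)C)[C@@H](C)CO[Si](C)(C)C(C)(C)C | intermediate
25 | 4-[(S)-1-{2-[(2R,3R)-4-(tert-butyldimethylsilyloxy)-3-methyl-2-(3-methylbut-2-en-1-yl)butyl]-3,5-bis(methoxymethoxy)phenoxy}-3-(triethylsilyloxy)propyl]-3-methoxyphenyl acetate | COc1cc(OC(C)=O)ccc1[C@@H](Oc1cc(OCOC)cc(OCOC)c1C[C@@H](CC=C(C)C)[C@@H](C)CO[Si](C)(C)C(C)(C)C)CCO[Si](CC)(CC)CC | intermediate
26 | 4-[(S)-1-{2-[(2R,3R)-4-(tert-butyldimethylsilyloxy)-3-methyl-2-(3-methylbut-2-en-1-yl)butyl]-3,5-bis(methoxymethoxy)phenoxy}-3-hydroxypropyl]-3-methoxyphenyl acetate | COc1cc(OC(C)=O)ccc1[C@@H](Oc1cc(OCOC)cc(OCOC)c1C[C@@H](CC=C(C)C)[C@@H](C)CO[Si](C)(C)C(C)(C)C)CCO | intermediate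
27 | 4-[(S)-1-{2-[(2R,3R)-4-(tert-butyldimethylsilyloxy)-3-methyl-2-(3-methylbut-2-en-1-yl)butyl]-3,5-bis(methoxymethoxy)phenoxy}-3-oxopropyl]-3-methoxyphenyl acetate, formed in situ | COc1cc(OC(C)=O)ccc1[C@@H](Oc1cc(OCOC)cc(OCOC)c1C[C@@H](CC=C(C)C)[C@@H](C)CO[Si](C)(C)C(C)(C)C)CC=O | intermediate
28 | (S)-3-(4-acetoxy-2-methoxyphenyl)-3-{2-[(2R,3R)-4-(tert-butyldimethylsilyloxy)-3-methyl-2-(3-methylbut-2-en-1-yl)butyl]-3,5-bis(methoxymethoxy)phenoxy}propanoic acid | COc1cc(OC(C)=O)ccc1[C@@H](Oc1cc(OCOC)cc(OCOC)c1C[C@@H](CC=C(C)C)[C@@H](C)CO[Si](C)(C)C(C)(C)C)CC(=O)O | intermediate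
29 | mixed anhydride of acid 28 and trifluoroacetic acid, formed in situ | COc1cc(OC(C)=O)ccc1[C@@H](Oc1cc(OCOC)cc(OCOC)c1C[C@@H](CC=C(C)C)[C@@H](C)CO[Si](C)(C)C(C)(C)C)CC(=O)OC(=O)C(F)(F)F | intermediate
30 | (2S)-2-(4-acetoxy-2-methoxyphenyl)-8-[(2R,3R)-4-(tert-butyldimethylsilyloxy)-3-methyl-2-(3-methylbut-2-en-1-yl)butyl]-5,7-bis(methoxymethoxy)chroman-4-one | COc1cc(OC(C)=O)ccc1[C@@H]1CC(=O)c2c(OCOC)cc(OCOC)c(C[C@@H](CC=C(C)C)[C@@H](C)CO[Si](C)(C)C(C)(C)C)c2O1 | intermediate
31 | (2S)-5,7-dihydroxy-2-(4-hydroxy-2-methoxyphenyl)-8-[(2R,3R)-4-hydroxy-3-methyl-2-(3-methylbut-2-en-1-yl)butyl]chroman-4-one | COc1cc(O)ccc1[C@@H]1CC(=O)c2c(O)cc(O)c(C[C@@H](CC=C(C)C)[C@@H](C)CO)c2O1 | target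

Total step count: 18 steps.
Longest linear sequence: 11 steps (steps 1–6, then 14–18).

**Steps most likely to fail**

**Step 17.**
- What may go wrong: ionisation of the C2–O1 bond, with loss of configuration or cleavage of the ether, and acid-induced loss of the MOM groups may outrun the acylation.
- Fallback: the closure is taken out of Brønsted-acidic medium by changing the electrophile from an acyl trifluoroacetate to an activated amide. It sets out from 28.
- The acid is condensed with Me2NH·HCl (amine as the limiting reagent to spare the acetate; EDC·HCl, 1-hydroxybenzotriazole, i-Pr2NEt, CH2Cl2, 0 °C) to give the N,N-dimethylamide F1.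
- (CF3SO2)2O and 2-chloropyridine (CH2Cl2, −78 to 0 °C) then generate the O-triflyl iminium ion. C4a attacks it in an intramolecular Vilsmeier–Haack-type acylation to give the cyclic iminium triflate F2.
- Aqueous NaHCO3 hydrolyses this to flavanone 30, where the route is rejoined.

**Step 13.**
- What may go wrong: partial ionisation of the activated carbinol may erode the inversion, the hydrazide base may cause elimination towards the styrene, and acetyl transfer to the phenoxide may compete.
- Fallback: the carbinol is taken out of the azodicarboxylate manifold and joined by a Mukaiyama oxidation–reduction condensation. No basic nitrogen anion is then present, and substitution takes place inside a tight phosphonium–phenoxide ion pair. It sets out from 22 and 15.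
- 22 is treated with Ph2PCl, Et3N and 4-dimethylaminopyridine (THF, 0 °C) to give the alkoxydiphenylphosphine F3.
- F3 is combined with 15 and 2,6-dimethyl-1,4-benzoquinone (CH2Cl2, rt) and should give the inverted ether 23, where the route is rejoined.
- Any C2 epimer that still forms is a diastereomer from 25 onward and can be removed by chromatography.

**Step 14.**
- What may go wrong: transmetalation and reductive elimination may be slow at a palladium aryl flanked by two ortho oxygen substituents, so that protodeiodination of the arene and β-hydride loss from the alkyl group take over.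
- Fallback: the C8–C1'' bond is made by polar carbonyl addition before the ether is formed, and the extra oxygen is removed through an ortho-quinone methide. It sets out from 15 and 11.
- 15 is silylated (TBSCl, imidazole) to the aryl silyl ether F4, which i-PrMgCl·LiCl (THF, −20 °C) converts into the arylmagnesium chloride F5.
- Alcohol 11 is oxidised with Dess–Martin periodinane and NaHCO3 to the aldehyde F6.
- Addition of F5 to F6 and quenching of the alkoxide with Ac2O gives the benzylic acetate F7. Both C1'' epimers form, which is of no consequence.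
- Bu4NF (1 equiv) together with NaBH4 (THF, 0 °C) removes the aryl silyl group, and the phenoxide expels acetate to give the ortho-quinone methide F8. Hydride adds to its exocyclic carbon to give the 2-alkylphenol F9.
- Mitsunobu reaction of F9 with 22 under the conditions of step 13 gives 25, where the route is rejoined.

Further compounds
F1 | step 17 | (S)-3-(4-acetoxy-2-methoxyphenyl)-3-{2-[(2R,3R)-4-(tert-butyldimethylsilyloxy)-3-methyl-2-(3-methylbut-2-en-1-yl)butyl]-3,5-bis(methoxymethoxy)phenoxy}-N,N-dimethylpropanamide | COc1cc(OC(C)=O)ccc1[C@@H](Oc1cc(OCOC)cc(OCOC)c1C[C@@H](CC=C(C)C)[C@@H](C)CO[Si](C)(C)C(C)(C)C)CC(=O)N(C)C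
F2 | step 17 | (2S)-4-(dimethyliminio)chroman triflate corresponding to flavanone 30 | COc1cc(OC(C)=O)ccc1[C@@H]1CC(=[N+](C)C)c2c(OCOC)cc(OCOC)c(C[C@@H](CC=C(C)C)[C@@H](C)CO[Si](C)(C)C(C)(C)C)c2O1.[O-]S(=O)(=O)C(F)(F)F
F3 | step 13 | 4-[(R)-1-(diphenylphosphanyloxy)-3-(triethylsilyloxy)propyl]-3-methoxyphenyl acetate | COc1cc(OC(C)=O)ccc1[C@H](OP(c1ccccc1)c1ccccc1)CCO[Si](CC)(CC)CC
F4 | step 14 | tert-butyl[2-iodo-3,5-bis(methoxymethoxy)phenoxy]dimethylsilane | COCOc1cc(OCOC)c(I)c(O[Si](C)(C)C(C)(C)C)c1
F5 | step 14 | [2-(tert-butyldimethylsilyloxy)-4,6-bis(methoxymethoxy)phenyl]magnesium chloride | COCOc1cc(OCOC)c([Mg]Cl)c(O[Si](C)(C)C(C)(C)C)c1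
F6 | step 14 | (S)-2-[(R)-1-(tert-butyldimethylsilyloxy)propan-2-yl]-5-methylhex-4-enal | O=C[C@@H](CC=C(C)C)[C@@H](C)CO[Si](C)(C)C(C)(C)C
F7 | step 14 | (2S)-1-[2-(tert-butyldimethylsilyloxy)-4,6-bis(methoxymethoxy)phenyl]-2-[(R)-1-(tert-butyldimethylsilyloxy)propan-2-yl]-5-methylhex-4-en-1-yl acetate (both epimers at the acetoxy carbon) | COCOc1cc(OCOC)c(C(OC(C)=O)[C@@H](CC=C(C)C)[C@@H](C)CO[Si](C)(C)C(C)(C)C)c(O[Si](C)(C)C(C)(C)C)c1
F8 | step 14 | ortho-quinone methide, 6-alkylidene-3,5-bis(methoxymethoxy)cyclohexa-2,4-dien-1-one carrying the side chain with both stereocentres unchanged | O=C1C=C(OCOC)C=C(OCOC)C1=C[C@@H](CC=C(C)C)[C@@H](C)CO[Si](C)(C)C(C)(C)C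
F9 | step 14 | 2-[(2R,3R)-4-(tert-butyldimethylsilyloxy)-3-methyl-2-(3-methylbut-2-en-1-yl)butyl]-3,5-bis(methoxymethoxy)phenol | Oc1cc(OCOC)cc(OCOC)c1C[C@@H](CC=C(C)C)[C@@H](C)CO[Si](C)(C)C(C)(C)C
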